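In a one-step world the substrate falls at a constant fractional rate k (pseudo-first-order), the target takes a fixed share of each loss, and the target curve is a ceiling times 1 − exp(−kt).

| flask | substrate | second nucleophile | gas | remark | time |
|---|---|---|---|---|---|
| red | 0.25 M | 0.72 M | 15 mM (held) | run made earlier |  |
| blue | 0.40 M | 0.72 M | 15 mM (held) | run made earlier |  |
| flask | 0.18 M | 0.720 M | 15 mM (held) |  | 80 min |

| run | time / min | target / % |
|---|---|---|
| red | 10.0 | 13.3 |
| red | 20.0 | 20.9 |
| red | 30.0 | 26.4 |
| red | 40.0 | 28.6 |
| red | 50.0 | 30.3 |
| red | 60.0 | 32.1 |
| blue | 4.00 | 4.9 |
| blue | 12.0 | 13.5 |
| blue | 25.0 | 21.5 |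
| blue | 40.0 | 28.1 |
| blue | 50.0 | 30.2 |
| blue | 60.0 | 31.9 |

(readings scatter by 0.5 percentage points)

* amount of target at 80 min, in percent of the substrate charged
* the change that raises the amount of target at 80 min, in percent of the substrate charged most ("none" if none brings more than 2 percentage points) (eta / beta / epsilon / none)
* amount of target at 80 min, in percent of the substrate charged, after beta

- at the start none of the gas is in solution

The red and blue runs read 32.1% and 31.9% at 60.0 min, a gap smaller than the scatter of 0.5 percentage points, but the blue reading of 21.5% at 25.0 min lies 2.1 points below the midpoint of the red readings on either side of it, more than the scatter, so the blue run, with the higher charge, reads as lagging the red run. In the red run, the rise after 20.0 min set against the rise before it gives k as 0.0499 /min and a first ceiling of 33.8%. Putting that ceiling back into the reading at 40.0 min gives k as 0.0468 /min and a new ceiling of 34.2%, the ceiling share, meaning the part of the charged substrate that can end as target.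

The settings can now be turned by hand, as my own reckoning. Taking the red ceiling over unchanged to the flask at 0.18 M, a charge lower than the red one, and with 80 min leaving 2.37% of the substrate unconverted on this k, the flask should read 33.4%. If what misses the target goes to the second nucleophile, doubling c(second nucleophile) halves the odds of target and brings the ceiling to 20.6%. Doubling the gas saturation doubles those odds and lifts the ceiling to 51.0%. Faster transfer has the lag of the blue run to work on, so by hand beta should bring a gain of the order of that 2.1 points.

The forecast says 34%, 35.5% after beta, and epsilon as the best change, holding that “Doubling the saturation concentration doubles the gas-to-nucleophile ratio”.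

The flask gives 33.6%, and epsilon is best, with changes of 17 points, 2 points for beta (reaching 35.7%) and −10 points for eta. A forecast this close fails if c(second nucleophile) strays: the answer has moved 5 points at 0.505 M and 1.01 M.

    intermediate → solvolysis product (k = 0.123 /s)
    gas ⇌ first nucleophile, rate k2*(csat - [first nucleophile]) (kL = 0.0154 /s)
    substrate → intermediate (k = 9.22 × 10⁻⁴ /s)
    first nucleophile + intermediate → target (k = 17.1 /M/s)
    second nucleophile + intermediate → other capture product (k = 0.425 /M/s)

The flask's products at 80.0 min are target 33.6%, other capture product 45.7% and solvolysis product 19.5%. In the neighbour flask with 0.29 M of second nucleophile, scaling the other-capture part of the ceiling's remainder with c(second nucleophile) gives a ceiling of 47.2%, hence 46.1% at 80 min. That neighbour flask reads 45.4%.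

The numbers in the tables were computed from invented constants, noise included.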